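## Structural features

Isodihydromaldoxin is an achiral diaryl ether: two benzene rings joined through a single oxygen that links C2 of ring A to C1' of ring B. There is no stereocentre, so nothing configurational has to be set. Ring A carries a methyl ester at C1, a methoxy group at C3 and a free hydroxyl at C5. Ring B carries a methyl group at C3', chlorine at C4', a free hydroxyl at C5' and a free carboxylic acid at C6'. The ether oxygen is crowded, because C1, C3 and C6' all bear substituents, so a late aromatic C–O coupling is hard. The fragile points are the two carboxyl groups in different states (ester on ring A, acid on ring B), the 2,6-dioxygenated benzoic acid of ring B (prone to decarboxylation in hot acid), the aryl chloride (sensitive to reduction) and the para-oxygenated ring A phenol (oxidisable to a quinone). The real difficulty is to forge the hindered ether while telling apart two carboxyl groups and four ring oxygens, of which one stays a methyl ether and two end as free phenols. The key step exploits the contiguous array on ring B: C1' (ether oxygen), C6' (carboxyl carbon) and C5' (oxygen). A nucleophile at C1' and an electrophile at C6' next to an alkoxy group on C5' is exactly the addition pattern of a 3-alkoxybenzyne whose triple bond lies between C1' and C6'.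

## Logic of the disconnections

22 goes back to 21 by cutting the O–CH2Ph bond at C5 and the O–CH3 bond at C5'. Both phenols are kept masked so that no acidic O–H is present in the anionic and palladium steps. The forward step must cleave these two groups and leave the C3 methyl ether, the methyl ester and the C–Cl bond alone; the carboxyl group on C6' beside the C5' oxygen is what makes that distinction possible.

21 goes back to 20 by cutting the bond between C1 and its ester carbon. A C1 ester present earlier would be acylated by the C6' carbanion of the key step, so bromine stands in for it. The gain is that the two carboxyl groups are told apart simply by the order in which they appear. The demand is a carbonylation of a hindered, electron-rich C–Br bond in the presence of a free acid and a C–Cl bond.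

20 goes back to 17 (from 16), 18 (from 11) and CO2 by cutting the O–C1' bond and the bond from C6' to the carboxyl carbon. These two bonds sit on adjacent carbons next to the C5' oxygen. The cut gives two benzene pieces of similar size and makes the route convergent. The forward step needs addition of the oxygen nucleophile at C1' only, and capture of the C6' carbanion by CO2 faster than by any proton.

11 goes back through 10 to 9 (O–S bond), then to 5 (C–Si bond, through 6, 7 and 8), then to 4 (carbamate C–O bond). The silicon has to sit between two oxygen substituents, which is the position a carbamate and a methoxy group jointly direct a lithium base to. The demand is lithiation at that one C–H with the C–Cl bond untouched, and a carbamate that comes off under mild base.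

4 goes back through 3 to 2 by exchanging the phenolic C–O bond for a C–H bond, and 2 goes back to 1 by cutting O–CH3. Electrophilic chlorination of the chlorine-free phenol would have three activated positions to choose from. Buying the chlorine in place and introducing the oxygen at the only unhindered C–H removes the regiochemical question. The demand is a C–H functionalisation governed purely by sterics.

16 goes back to 14 by cutting O–CH2Ph, and 14 goes back through 13 to 12 by exchanging the C4–O bond for the C–CHO bond. In 12 the bromine, the methoxy group and the hydroxyl that becomes the ether oxygen are already in their final positions. The demand is benzylation of only the unhindered oxygen of 14, which is arranged through 15.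

## Other disconnections considered

Alternative 1: The cut is made in ring A, at C1–C2 and C4–C5, so ring A is grown on a finished ring B instead of being bought. In the forward sense the aryloxy ketone A2 is deprotonated by a potassium alkoxide at its O–CH2 carbon and adds to the fumarate diester A3 (Michael, C1–C2). The methyl ketone enolate then closes onto the far ester (Claisen, C4–C5) to give the trans dione A1. Dehydrogenation, methylation of the C3 oxygen only and acid cleavage of the tert-butyl ester would follow. In its favour, the crowded ether is made as an alkyl aryl ether by plain phenol alkylation, which is better than the chosen plan on that point. The C1 ester arrives unambiguously with A3, so no carbonylation is needed, also a better point. Every reaction type has precedent, whereas the chosen key step has none. Against it, A1 holds the aryloxy group β to the ester carbonyl and α to a ketone, so enolisation can expel the ring B phenoxide. Aromatisation must add one double bond without that loss. The C3 and C5 oxygens must then be told apart, and the one to be methylated is the more hindered, which would cost a protect, methylate, deprotect sequence. The ketone may also enolise towards its methyl group and lead to the regioisomeric dione, and the two stereocentres of A1 are made only to be destroyed. On structure, the chosen plan keeps both rings aromatic throughout. On mechanism, it relies on one polar three-component event instead of an annulation plus an oxidation. On step economy, A2 needs a ring B phenol ester about as long to make as 11 and the end game is longer, so the alternative should be several steps longer. The final cleavage of the C5' methyl ether is common to both plans, an equal point.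

Alternative 2: The cut is made in ring B at C1'–C2' and C5'–C6', and ring A arrives complete, ester included, on the alkyne oxygen. In the forward sense the aryloxy ynoate A5 and the silyl ketene acetal diene A6 undergo a Diels–Alder reaction, with the nucleophilic CH2 terminus of A6 bonding to the oxygen-bearing alkyne carbon. Loss of the acetal methoxy group and desilylation then give A4. In its favour, the C5' oxygen appears directly as the free phenol, so no methyl ether has to be cleaved beside the C3 methoxy group, which is better than the chosen plan. The ring A ester is present from the start, also better. Only benzyl groups remain to be removed, and cycloaddition with aromatisation of ynoates and ketene acetal dienes is a known reaction class, whereas the chosen key step is not. Against it, A5 is a ynol ether of a phenol flanked by two ortho substituents; it is laborious to make and prone to hydration. Its oxygen donor lowers the dienophilicity and its reacting carbon is hindered, so forcing conditions are likely. Under those conditions A6, a moisture-sensitive chlorinated dienolate equivalent, may decompose or transfer silicon. The aromatisation may also expel the silyloxy group instead of the methoxy group. On structure, the alternative builds a hexasubstituted benzene from acyclic pieces where the chosen plan only decorates purchased rings. On mechanism, regiocontrol by polarity matching is about as dependable as regiocontrol by aryne distortion, an equal point. On step economy, A5 and A6 together should need roughly as many steps as 11 and 16, so the totals are comparable, also an equal point.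

Alternative 3: The cut is made in ring B at C3'–C4' and C5'–C6'. In the forward sense the aryloxy pyranone A8 is heated with the ketene acetal A9. The nucleophilic CHCl carbon of A9 bonds to the methyl-bearing terminus of the pyranone diene and the acetal carbon to the ester-bearing terminus. Decarboxylative opening of the bicyclic adduct and loss of one acetal methoxy group give A7. In its favour, the ether bond is made by addition–elimination on a pyranone carbon bearing a leaving group, a vinylogous acyl substitution that is easier than substitution on a benzene ring, which is better than the chosen plan on that point. Chlorine and the C5' oxygen arrive together with regiochemistry fixed by the polarity of A9, and the reaction type is known. Against it, A8 needs a pyranone carrying both a C3 ester and a C4 leaving group, and its hindered aryloxy donor lowers the reactivity of the diene. A9 is volatile and polymerises readily, and the temperatures needed put the benzyl ester and the crowded ether under stress. A7 still holds the C5' methyl ether, so the end game is the same chelation-controlled dealkylation as in the chosen plan, an equal point. On structure, ring B is again built de novo. On mechanism, a thermal cycloaddition–cycloreversion cascade replaces a polar three-component coupling. On step economy, the ring A phenol ester, the pyranone activation, the cycloaddition and the deprotection add up to about the same count as the chosen plan, so neither is clearly shorter.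

Key step: step 8

Assumption: 2-chloro-3-methylphenol (1) and 5-bromovanillin (12) are taken as purchasable; the C5' oxygen is carried as a methyl ether up to the last step; and, as the target has no stereocentre, no step has to set configuration.

## Steps

Step 1
Reactants: 1 2-chloro-3-methylphenol
Product: 2 2-chloro-1-methoxy-3-methylbenzene
Conditions: MeI, K2CO3, acetone, reflux
Reagents that add atoms: iodomethane, CI
Why: Williamson O-methylation of the phenoxide (SN2 on MeI); the phenol oxygen is the only nucleophilic site and the ortho chlorine only makes it more acidic.

Step 2
Reactants: 2 2-chloro-1-methoxy-3-methylbenzene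
Product: 4 4-chloro-3-methoxy-5-methylphenol, via arylboronic pinacol ester 3 (not isolated)
Conditions: [Ir(OMe)(cod)]2 (cat.), dtbpy, B2pin2, THF, 80 °C; then KHSO5 (as 2KHSO5·KHSO4·K2SO4), acetone/H2O, rt
Reagents that add atoms: potassium peroxymonosulfate, [K+].[O-]S(=O)(=O)OO (phenol oxygen); bis(pinacolato)diboron, CC1(C)OB(OC1(C)C)B1OC(C)(C)C(C)(C)O1 (boryl group of 3 only)
Why: Iridium-catalysed aromatic C–H borylation is sterically controlled, and C5 of 2 is the only ring C–H without an ortho substituent, so boron should enter para to chlorine; peroxymonosulfate then oxidises the C–B bond (aryl shift from boron to oxygen) to the phenol without touching chloride, methyl or methyl ether.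

Step 3
Reactants: 4 4-chloro-3-methoxy-5-methylphenol
Product: 5 4-chloro-3-methoxy-5-methylphenyl N-(propan-2-yl)carbamate
Conditions: iPrNCO, Et3N (cat.), CH2Cl2, rt
Reagents that add atoms: isopropyl isocyanate, CC(C)N=C=O
Why: Base-catalysed addition of the phenol O–H to the isocyanate gives the N-monoalkyl carbamate, a strong ortho-directing group that can later be removed by mild base because it keeps an N–H.

Step 4
Reactants: 5 4-chloro-3-methoxy-5-methylphenyl N-(propan-2-yl)carbamate
Product: 9 4-chloro-3-methoxy-5-methyl-2-(trimethylsilyl)phenyl N-(propan-2-yl)carbamate, via N-silyl carbamate 6 (not isolated), via aryllithium 7 (not isolated), via doubly silylated carbamate 8 (not isolated)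
Conditions: TMSOTf, TMEDA, Et2O, 0 °C to rt; n-BuLi, TMEDA, −78 °C; TMSCl, −78 °C to rt; aq. NaHSO4
Reagents that add atoms: chlorotrimethylsilane, C[Si](C)(C)Cl; trimethylsilyl trifluoromethanesulfonate, C[Si](C)(C)OS(=O)(=O)C(F)(F)F (nitrogen silyl group of 6, 7 and 8 only)
Why: Directed ortho metalation: once the N–H is capped in situ as N–SiMe3, n-BuLi/TMEDA should remove the ring hydrogen between the carbamate and methoxy oxygens, the most acidic and doubly coordinated site, and Me3SiCl traps the aryllithium at −78 °C before an anionic ortho-Fries shift can start; the chlorine has no ortho hydrogen, so no elimination pathway is open, and the N–Si bond is hydrolysed on acidic work-up.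

Step 5
Reactants: 9 4-chloro-3-methoxy-5-methyl-2-(trimethylsilyl)phenyl N-(propan-2-yl)carbamate
Product: 11 4-chloro-3-methoxy-5-methyl-2-(trimethylsilyl)phenyl trifluoromethanesulfonate, via ortho-silyl phenol 10 (not isolated)
Conditions: DBU, Et2NH, MeCN, 40 °C; then PhNTf2, rt
Reagents that add atoms: N-phenylbis(trifluoromethanesulfonimide), O=S(=O)(N(c1ccccc1)S(=O)(=O)C(F)(F)F)C(F)(F)F
Why: DBU removes the carbamate N–H and the anion fragments (E1cB) to the phenoxide and isopropyl isocyanate, which Et2NH scavenges as a urea; the phenoxide is then sulfonylated by PhNTf2 in the same flask, under conditions mild enough to spare the ortho C–Si bond.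

Step 6
Reactants: 12 5-bromovanillin (3-bromo-4-hydroxy-5-methoxybenzaldehyde)
Product: 14 2-bromo-6-methoxybenzene-1,4-diol, via aryl formate 13 (not isolated)
Conditions: H2O2 (30% aq.), NaOH, THF/H2O, 0 °C to rt; then Na2S2O4, aq. HCl
Reagents that add atoms: hydrogen peroxide, OO
Why: Dakin oxidation: hydroperoxide adds to the aldehyde para to the phenoxide, the electron-rich aryl group migrates to oxygen and the formate is hydrolysed in the basic medium; dithionite in the work-up returns any quinone to the hydroquinone.

Step 7
Reactants: 14 2-bromo-6-methoxybenzene-1,4-diol
Product: 16 4-(benzyloxy)-2-bromo-6-methoxyphenol, via disodium diolate 15 (not isolated)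
Conditions: NaH (2.2 equiv), degassed DMF/THF, 0 °C; BnBr (1.0 equiv), 0 °C to rt; aq. NH4Cl
Reagents that add atoms: benzyl bromide, BrCc1ccccc1; sodium hydride, [Na+].[H-] (counter-ions of 15 only)
Why: Williamson benzylation under dianion control: with both hydroxyls deprotonated, the C4 oxyanion (no ortho substituent, conjugate base of the less acidic hydroxyl) is both the more basic and the more accessible one, while the C1 oxyanion is flanked by bromine and methoxy and tied up in a sodium chelate, so one equivalent of BnBr should react at the C4 oxygen.

Step 8
Reactants: 16 4-(benzyloxy)-2-bromo-6-methoxyphenol; 11 4-chloro-3-methoxy-5-methyl-2-(trimethylsilyl)phenyl trifluoromethanesulfonate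
Product: 20 6-[4-(benzyloxy)-2-bromo-6-methoxyphenoxy]-3-chloro-2-methoxy-4-methylbenzoic acid, via potassium phenoxide 17 (not isolated), via aryne 18 (not isolated), via aryl anion 19 (not isolated)
Conditions: 16 (1.5 equiv), KH, THF, 0 °C; then CO2 (1 atm), KF, 18-crown-6, slow addition of 11, THF, 0 °C to rt; aq. HCl
Reagents that add atoms: carbon dioxide, O=C=O
Why: Proposed new method: fluoride attacks the silicon of 11 and triflate leaves to give aryne 18, whose C1'–C6' triple bond is distorted by the inductively withdrawing methoxy group on C5' so that C1' is the more electrophilic carbon; phenoxide 17 adds through oxygen at C1' (O–C1' bond) and leaves aryl anion 19 on C6', between two oxygen-bearing carbons, which attacks CO2 (C6'–carboxyl bond) to give the carboxylate that is protonated on work-up. The closest known reaction types are the three-component coupling of arynes with amines and CO2 to anthranilic acids and the O-arylation of phenols by arynes released from ortho-silylaryl triflates; the present step merges the two with an anionic oxygen nucleophile in place of the neutral amine. No ring is closed and no stereocentre is formed. Regioselectivity at the aryne is needed and is secured by the single flanking methoxy group, the other neighbour of the triple bond (C2') being a C–H. Capture of 19 by CO2 in preference to a proton is secured by preforming 17 with KH so that no O–H is present, by THF in place of a C–H acidic solvent and by the CO2 atmosphere. O-arylation in preference to C-arylation of the ambident phenoxide is secured by the substituents on both ortho positions and on the para position of 17. Bromine on ring A is inert towards 19, whereas an ester there would be acylated to a xanthone, and slow addition of 11 to an excess of 17 keeps the product carboxylate from adding to a second aryne.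

Step 9
Reactants: 20 6-[4-(benzyloxy)-2-bromo-6-methoxyphenoxy]-3-chloro-2-methoxy-4-methylbenzoic acid
Product: 21 6-[4-(benzyloxy)-2-methoxy-6-(methoxycarbonyl)phenoxy]-3-chloro-2-methoxy-4-methylbenzoic acid
Conditions: Pd(OAc)2 (cat.), Xantphos, CO (1 atm), Et3N, MeOH, 70 °C
Reagents that add atoms: carbon monoxide, [C-]#[O+]; methanol, CO
Why: Palladium-catalysed alkoxycarbonylation: oxidative addition of the C1–Br bond to zerovalent palladium, CO insertion and methanolysis of the acylpalladium, which the wide-bite-angle Xantphos ligand allows at atmospheric pressure; the hindered electron-rich C–Cl bond should not react at this temperature, and the ring B acid sits as its triethylammonium salt, so only the new carboxyl becomes a methyl ester.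

Step 10
Reactants: 21 6-[4-(benzyloxy)-2-methoxy-6-(methoxycarbonyl)phenoxy]-3-chloro-2-methoxy-4-methylbenzoic acid
Product: 22 isodihydromaldoxin (3-chloro-2-hydroxy-6-[4-hydroxy-2-methoxy-6-(methoxycarbonyl)phenoxy]-4-methylbenzoic acid)
Conditions: BCl3, C6HMe5, CH2Cl2, −78 to 0 °C; H2O
Reagents that add atoms: none
Why: Lewis-acid dealkylation: BCl3 ionises the benzyl ether at low temperature and pentamethylbenzene traps the benzyl cation, while boron bound to the C6' carboxyl chelates the neighbouring C5' methoxy oxygen so that chloride removes its methyl group; the C3 methoxy group has no carbonyl neighbour, the methyl ester is not cleaved at 0 °C, and no reductant touches the C–Cl bond.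

## Compound list

1 | 2-chloro-3-methylphenol | Cc1cccc(O)c1Cl | starting material
2 | 2-chloro-1-methoxy-3-methylbenzene | COc1cccc(C)c1Cl | intermediate
3 | 2-(4-chloro-3-methoxy-5-methylphenyl)-4,4,5,5-tetramethyl-1,3,2-dioxaborolane | COc1cc(B2OC(C)(C)C(C)(C)O2)cc(C)c1Cl | intermediate
4 | 4-chloro-3-methoxy-5-methylphenol | COc1cc(O)cc(C)c1Cl | intermediate
5 | 4-chloro-3-methoxy-5-methylphenyl N-(propan-2-yl)carbamate | COc1cc(OC(=O)NC(C)C)cc(C)c1Cl | intermediate
6 | 4-chloro-3-methoxy-5-methylphenyl N-(propan-2-yl)-N-(trimethylsilyl)carbamate | COc1cc(OC(=O)N(C(C)C)[Si](C)(C)C)cc(C)c1Cl | intermediate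
7 | 2-lithio derivative of 6 (lithium on the ring carbon between the carbamate and methoxy oxygens) | COc1c(Cl)c(C)cc(OC(=O)N(C(C)C)[Si](C)(C)C)c1[Li] | intermediate
8 | 4-chloro-3-methoxy-5-methyl-2-(trimethylsilyl)phenyl N-(propan-2-yl)-N-(trimethylsilyl)carbamate | COc1c(Cl)c(C)cc(OC(=O)N(C(C)C)[Si](C)(C)C)c1[Si](C)(C)C | intermediate
9 | 4-chloro-3-methoxy-5-methyl-2-(trimethylsilyl)phenyl N-(propan-2-yl)carbamate | COc1c(Cl)c(C)cc(OC(=O)NC(C)C)c1[Si](C)(C)C | intermediate
10 | 4-chloro-3-methoxy-5-methyl-2-(trimethylsilyl)phenol | COc1c(Cl)c(C)cc(O)c1[Si](C)(C)C | intermediate
11 | 4-chloro-3-methoxy-5-methyl-2-(trimethylsilyl)phenyl trifluoromethanesulfonate | COc1c(Cl)c(C)cc(OS(=O)(=O)C(F)(F)F)c1[Si](C)(C)C | intermediate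
12 | 5-bromovanillin (3-bromo-4-hydroxy-5-methoxybenzaldehyde) | COc1cc(C=O)cc(Br)c1O | starting material
13 | 3-bromo-4-hydroxy-5-methoxyphenyl formate | COc1cc(OC=O)cc(Br)c1O | intermediate
14 | 2-bromo-6-methoxybenzene-1,4-diol | COc1cc(O)cc(Br)c1O | intermediate
15 | disodium 2-bromo-6-methoxybenzene-1,4-bis(olate) | [Na+].[Na+].COc1cc([O-])cc(Br)c1[O-] | intermediate
16 | 4-(benzyloxy)-2-bromo-6-methoxyphenol | COc1cc(OCc2ccccc2)cc(Br)c1O | intermediate
17 | potassium 4-(benzyloxy)-2-bromo-6-methoxyphenolate | [K+].COc1cc(OCc2ccccc2)cc(Br)c1[O-] | intermediate
18 | 4-chloro-3-methoxy-5-methylbenzyne (4-chloro-3-methoxy-5-methyl-1,2-didehydrobenzene) | COC1=C(Cl)C(C)=CC#C1 | intermediate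
19 | potassium 2-[4-(benzyloxy)-2-bromo-6-methoxyphenoxy]-5-chloro-6-methoxy-4-methylbenzen-1-ide | [K+].COc1cc(OCc2ccccc2)cc(Br)c1Oc1cc(C)c(Cl)c(OC)[c-]1 | intermediate
20 | 6-[4-(benzyloxy)-2-bromo-6-methoxyphenoxy]-3-chloro-2-methoxy-4-methylbenzoic acid | COc1cc(OCc2ccccc2)cc(Br)c1Oc1cc(C)c(Cl)c(OC)c1C(=O)O | intermediate
21 | 6-[4-(benzyloxy)-2-methoxy-6-(methoxycarbonyl)phenoxy]-3-chloro-2-methoxy-4-methylbenzoic acid | COC(=O)c1cc(OCc2ccccc2)cc(OC)c1Oc1cc(C)c(Cl)c(OC)c1C(=O)O | intermediate
22 | isodihydromaldoxin (3-chloro-2-hydroxy-6-[4-hydroxy-2-methoxy-6-(methoxycarbonyl)phenoxy]-4-methylbenzoic acid) | COC(=O)c1cc(O)cc(OC)c1Oc1cc(C)c(Cl)c(O)c1C(=O)O | target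

## Step count and least certain steps

Total: 10 steps. Longest linear sequence: 8 steps (steps 1 to 5, then 8, 9 and 10); the ring A branch (steps 6 and 7) joins at step 8.

Step 8 (key step). The most likely failure is quenching of the C6' carbanion by a stray proton before it meets CO2. The second is sequestration of the phenoxide as its carbonate under CO2, which slows the addition so that the aryne is consumed by fluoride or by the product carboxylate. Both follow from the fact that the oxygen nucleophile is anionic, hindered and in reversible equilibrium with CO2. The fallback uses only known chemistry; it sets out from 2 and 16 and comes back at 20. Compound 2 is borylated as in step 2 but 3 is isolated, and bromodeboronation with CuBr2 in aqueous methanol gives 5-bromo-2-chloro-1-methoxy-3-methylbenzene F1. Deprotonation of the C–H between bromine and methoxy with LiN(iPr)2 in THF at −78 °C and quenching with CO2 gives 6-bromo-3-chloro-2-methoxy-4-methylbenzoic acid F2. A copper-catalysed Ullmann condensation of F2 with 16 (CuI, K2CO3, pyridine/DMF, heat) then gives 20; the ortho carboxylate activates the C–Br bond of F2 over the unactivated bromide of 16.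

Step 7. The likely failure is loss of site selectivity, meaning alkylation at the hindered oxygen or at both, together with air oxidation of the electron-rich dianion. The two oxyanions differ only moderately in basicity, and the selectivity rests on that difference plus sterics. The fallback sets out from 12 and comes back at 16. Protection of the hindered hydroxyl with chloromethyl methyl ether and iPr2NEt gives 3-bromo-5-methoxy-4-(methoxymethoxy)benzaldehyde F3. Baeyer–Villiger oxidation with mCPBA gives 3-bromo-5-methoxy-4-(methoxymethoxy)phenyl formate F4, and methanolysis (K2CO3, MeOH) gives 3-bromo-5-methoxy-4-(methoxymethoxy)phenol F5. Benzylation (BnBr, K2CO3, DMF) gives 5-(benzyloxy)-1-bromo-3-methoxy-2-(methoxymethoxy)benzene F6, and HCl in methanol removes the acetal to give 16. This is two steps longer, but the two oxygens are never in competition.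

Step 9. The likely failure is stalling of the catalytic cycle. Oxidative addition at a bromide flanked by the bulky aryloxy group is slow. The neighbouring ring B carboxylate may also chelate the arylpalladium intermediate, or capture the acylpalladium as a cyclic anhydride whose opening by methanol need not be selective. The fallback sets out from 20 and comes back at 22. Esterification with BnBr and K2CO3 gives benzyl 6-[4-(benzyloxy)-2-bromo-6-methoxyphenoxy]-3-chloro-2-methoxy-4-methylbenzoate F7. The same methoxycarbonylation, now without a free carboxylate, gives benzyl 6-[4-(benzyloxy)-2-methoxy-6-(methoxycarbonyl)phenoxy]-3-chloro-2-methoxy-4-methylbenzoate F8. BCl3 with pentamethylbenzene then removes the benzyl ester, the benzyl ether and the C5' methyl group to give 22.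

Step 10. The likely failure is incomplete discrimination between the two aryl methyl ethers when the mixture is warmed to complete the chelation-assisted demethylation, or ring benzylation by the benzyl cation if trapping is too slow. Debenzylation and demethylation have different temperature optima and are forced into one operation. The fallback sets out from 21 and comes back at 22. Hydrogenolysis of the benzyl ether (H2, Pd/C, EtOAc, 1 atm, short reaction time to spare the C–Cl bond) gives 3-chloro-6-[4-hydroxy-2-methoxy-6-(methoxycarbonyl)phenoxy]-2-methoxy-4-methylbenzoic acid F9. The chelated C5' methyl ether is then cleaved on its own with BCl3 in CH2Cl2 at the lowest temperature that suffices, with no benzyl cation present, to give 22.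

## Further compounds

F1 | step 8 | 5-bromo-2-chloro-1-methoxy-3-methylbenzene | COc1cc(Br)cc(C)c1Cl
F2 | step 8 | 6-bromo-3-chloro-2-methoxy-4-methylbenzoic acid | COc1c(Cl)c(C)cc(Br)c1C(=O)O
F3 | step 7 | 3-bromo-5-methoxy-4-(methoxymethoxy)benzaldehyde | COCOc1c(Br)cc(C=O)cc1OC
F4 | step 7 | 3-bromo-5-methoxy-4-(methoxymethoxy)phenyl formate | COCOc1c(Br)cc(OC=O)cc1OC
F5 | step 7 | 3-bromo-5-methoxy-4-(methoxymethoxy)phenol | COCOc1c(Br)cc(O)cc1OC
F6 | step 7 | 5-(benzyloxy)-1-bromo-3-methoxy-2-(methoxymethoxy)benzene | COCOc1c(Br)cc(OCc2ccccc2)cc1OC
F7 | step 9 | benzyl 6-[4-(benzyloxy)-2-bromo-6-methoxyphenoxy]-3-chloro-2-methoxy-4-methylbenzoate | COc1cc(OCc2ccccc2)cc(Br)c1Oc1cc(C)c(Cl)c(OC)c1C(=O)OCc1ccccc1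
F8 | step 9 | benzyl 6-[4-(benzyloxy)-2-methoxy-6-(methoxycarbonyl)phenoxy]-3-chloro-2-methoxy-4-methylbenzoate | COC(=O)c1cc(OCc2ccccc2)cc(OC)c1Oc1cc(C)c(Cl)c(OC)c1C(=O)OCc1ccccc1
F9 | step 10 | 3-chloro-6-[4-hydroxy-2-methoxy-6-(methoxycarbonyl)phenoxy]-2-methoxy-4-methylbenzoic acid | COC(=O)c1cc(O)cc(OC)c1Oc1cc(C)c(Cl)c(OC)c1C(=O)O
A1 | alternative 1 | racemic trans methyl 2-[2-(tert-butoxycarbonyl)-4-chloro-3-methoxy-5-methylphenoxy]-3,5-dioxocyclohexane-1-carboxylate (one enantiomer drawn) | COC(=O)[C@@H]1CC(=O)CC(=O)[C@H]1Oc1cc(C)c(Cl)c(OC)c1C(=O)OC(C)(C)C
A2 | alternative 1 | tert-butyl 3-chloro-2-methoxy-4-methyl-6-(2-oxopropoxy)benzoate | CC(=O)COc1cc(C)c(Cl)c(OC)c1C(=O)OC(C)(C)C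
A3 | alternative 1 | dimethyl fumarate | COC(=O)/C=C/C(=O)OC
A4 | alternative 2 | benzyl 6-[4-(benzyloxy)-2-methoxy-6-(methoxycarbonyl)phenoxy]-3-chloro-2-hydroxy-4-methylbenzoate | COC(=O)c1cc(OCc2ccccc2)cc(OC)c1Oc1cc(C)c(Cl)c(O)c1C(=O)OCc1ccccc1
A5 | alternative 2 | benzyl 3-[4-(benzyloxy)-2-methoxy-6-(methoxycarbonyl)phenoxy]prop-2-ynoate | COC(=O)c1cc(OCc2ccccc2)cc(OC)c1OC#CC(=O)OCc1ccccc1
A6 | alternative 2 | [(2-chloro-1-methoxy-3-methylbuta-1,3-dien-1-yl)oxy]trimethylsilane | COC(O[Si](C)(C)C)=C(Cl)C(C)=C
A7 | alternative 3 | benzyl 6-[4-(benzyloxy)-2-methoxy-6-(methoxycarbonyl)phenoxy]-3-chloro-2-methoxy-4-methylbenzoate | COC(=O)c1cc(OCc2ccccc2)cc(OC)c1Oc1cc(C)c(Cl)c(OC)c1C(=O)OCc1ccccc1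
A8 | alternative 3 | benzyl 4-[4-(benzyloxy)-2-methoxy-6-(methoxycarbonyl)phenoxy]-6-methyl-2-oxo-2H-pyran-3-carboxylate | COC(=O)c1cc(OCc2ccccc2)cc(OC)c1OC1=C(C(=O)OCc2ccccc2)C(=O)OC(C)=C1
A9 | alternative 3 | 2-chloro-1,1-dimethoxyethene | COC(OC)=CCl
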